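All compound numbers below are those of the steps and of the compound list.

## Analysis of the target

Target 22 is an achiral diaryl ether of two p-cymene-type rings and has no stereocentre, so the whole problem is one of regiochemistry and steric access. Ring A (A1 ether carbon, A2 isopropyl, A3 H, A4 methoxy, A5 methyl, A6 H) is the aryl residue of 4-methoxythymol 3; ring B is pentasubstituted (B1 aryloxy, B2 methyl, B3 methoxy, B4 hydrogen, B5 isopropyl, B6 hydroxyl). The bridging oxygen is flanked by the A2 isopropyl on one side and by both the B2 methyl and the B6 hydroxyl on the other, and both rings are electron-rich; this is the worst case for Ullmann or SNAr ether formation between two finished arenes. Ring B carries three oxygens in a 1,2,4-pattern (B1 and B6 ortho, B3 para to B6) that bear three different groups (aryl, methyl, hydrogen) and must be told apart. The free B6 hydroxyl para to the B3 methoxy makes ring B a hydroquinone mono-ether, easily oxidised to a quinone, so nothing oxidising may follow its unveiling, and the aryl methyl ethers exclude harsh Lewis acids late in the route. The strategy rests on three relationships inside ring B: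
- the B1(O-aryl)–B2(CH3) pair is the C≡C unit of the aryl propynyl ether 9;
- the B1 oxygen is meta to the B3 oxygen, the pattern that a cyclobutenone–ynol ether benzannulation delivers, with B4–B5(isopropyl)–B6 coming from C4–C3–C2 of 3-isopropylcyclobutenone 14;
- the last oxygen (B6) is para to the B3 oxygen, the position at which a phenol is oxidised to a para-quinone.

## Retrosynthetic reasoning

**22 to 21 (B3 O–CH3).** The methyl ether on B3 is cut first, leading back to hydroquinone 21. Its two hydroxyls sit in very different surroundings: B3–OH lies between a methyl group and a ring hydrogen, B6–OH between an isopropyl group and the twisted aryloxy group. One O-methylation under mild base should therefore go to B3, and the B6 phenol of the target never needs a protecting group.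

**21 to 20 to 19 (B6–O).** The B6 oxygen is removed next: hydroquinone 21 comes from quinone 20 by reduction, and 20 from phenol 19 by oxidation at the position para to its hydroxyl. In 19 the ortho position B2 is blocked by methyl, so only B4 competes, and phenols with a free para position are oxidised there in preference. This cut is chosen because it reduces ring B to a 1,3-dioxygenated arene, which is what the ring-forming step makes.

**19 to 9 + 14 (B2–B3, B1–B6, B3–B4).** Ring B is taken apart into a two-carbon unit (B1 and B2, the alkyne carbons of aryl propynyl ether 9) and a four-carbon unit (B3, B4, B5, B6, which are C1, C4, C3, C2 of cyclobutenone 14). Forward, 14 opens to vinylketene 15, which adds to 9 to give cyclobutenone 16. Ring opening to dienylketene 17, six-electron closure to dienone 18 and tautomerisation then give 19. The cut is made here and not at the diaryl ether because the crowded C–O bond is then never formed on an arene: the oxygen is already on B1 while B1 is still an sp carbon. The forward reaction has to join the methyl-bearing alkyne carbon to the ketene carbonyl carbon and the aryloxy carbon to the ketene α-carbon; the polarity of both partners demands exactly this.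

**9 to 6 to 3 + 4 (C(sp)–CH3, then O–C(sp)).** The propynyl methyl is cut back to lithium acetylide 8, which arises from dichlorovinyl ether 6 by double elimination and halogen–lithium exchange through chloroalkyne 7. Ether 6 is cut at its O–C bond to 4-methoxythymol 3 and trichloroethylene 4, which react through dichloroacetylene 5. The hindered phenoxide of 3 only has to attack a small sp carbon, so the ortho isopropyl group is no obstacle.

**3 to 2 to 1 (A4–O).** The A4 methoxy group is cut to bromide 2, and the C–Br bond to thymol 1. The hydroxyl of 1 directs bromination to its free para position, which is exactly A4, and copper-catalysed methoxylation then exchanges bromine for methoxy.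

**14 to 13 to 10 + 11.** Cyclobutenone 14 is traced to its 4,4-dichloro derivative 13, and this to 3-methylbut-1-yne 10 and dichloroketene 12, made in the flask from trichloroacetyl chloride 11. The [2+2] orientation puts the isopropyl group on C3, and reductive dechlorination then gives 14.

## Alternatives that were turned down

**Alternative 1:** The ether bond between the bridging oxygen and ring A is made intramolecularly. Depside A1 joins the B6 oxygen of a ring-B catechol to a 2-fluorobenzoyl unit, whose carbonyl carbon stands where the A2 isopropyl will be. With Cs2CO3 in DMF the B1 phenoxide displaces fluoride and closes the seven-membered ring of depsidone A2. The lactone is then opened by two methyl nucleophiles (freeing B6–OH) and the tertiary benzylic alcohol is deoxygenated to the isopropyl group.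
- For: the hindered ether is formed within a ring, the ester both tethers and activates, and the lactone is a masked isopropyl plus phenol. All three ring-B oxygens are in place and differentiated before the coupling, so no late oxidation and no selective methylation are needed; on this point it is stronger than the chosen route.
- Against: the fluorine-bearing carbon is para to the ring-A methoxy group, so only one ortho ester activates an electron-rich ring for SNAr.
- Against: A1 is a catechol mono-ester. Under carbonate the acyl group can shift to the B1 oxygen, after which the B6 oxygen would close to the regioisomeric depsidone; the positions of ether and ester oxygen are therefore not secured.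
- Against: the pentasubstituted catechol and the fluoro acid each need a regiocontrolled multi-step synthesis, and three more operations follow the key step.
- Comparison: the chosen route builds ring B and its substitution pattern in one step from two small pieces, attaches the ether oxygen with no acyl-shift ambiguity, and is shorter.

**Alternative 2:** Ring B is made as a carbocycle by ring-closing metathesis and aromatised afterwards. The acyclic dienone A3 carries the aryloxy group α to the ketone. RuCl2(=CHPh)(PCy3)(H2IMes), the second-generation Grubbs catalyst, closes it at B4=B5 to cyclohexenone A4 with loss of ethylene. β-Elimination of the tertiary hydroxyl and tautomerisation would then give the target phenol directly.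
- For: the ether bond is an easy alkylation of a phenoxide next to a ketone, every substituent is placed by acyclic chemistry, and aromatisation leaves B6–OH and B3–OMe already differentiated. On this last point it is stronger than the chosen route.
- Against: the metathesis must form a trisubstituted enone double bond carrying isopropyl from an electron-poor 1,1-disubstituted alkene, a slow case for ruthenium carbenes.
- Against: three stereocentres are made only to be destroyed. The tertiary β-hydroxy ketone can undergo retro-aldol cleavage, and its assembly needs an unfavourable aldol addition to a ketone. A4 may also lose methanol (the B3 methoxy is allylic and γ to the carbonyl) instead of water.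
- Comparison: the chosen route needs no stereocontrol, makes ring B by a pericyclic cascade whose regiochemistry is intrinsic, and takes far fewer steps. It pays for this with one late oxidation.

**Alternative 3:** Ring B comes from a squarate-derived four-membered ring. The 4-alkenyl-4-silyloxycyclobutenone A5 is heated in toluene, opens to a dienylketene and closes by six-electron electrocyclisation (bond B3–B4) to the hydroquinone mono-silyl ether A6. Methylation of the free B3–OH and desilylation would finish the synthesis.
- For: the same reliable ring-opening and closure as in the chosen route, but all three oxygens arrive in the key step with B3–OH free and B6–O silylated. No oxidation and no selective methylation follow, so its endgame is clearly stronger.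
- Against: A5 needs a cyclobutenedione carrying the hindered aryloxy group as a vinylogous aryl ester. The alkenyllithium that brings in B4–B5 can displace the good aryloxide leaving group by addition–elimination instead of adding to the carbonyl.
- Against: the tertiary alkoxide must then be silylated, and the sequence from a squarate ester is linear (methyl introduction, aryloxy exchange, alkenyl addition, silylation, thermolysis, methylation, desilylation).
- Comparison: the chosen route is convergent from two fragments of two and four steps and forms the ether bond on trichloroethylene with no competing substitution. It accepts in exchange a late phenol-to-quinone oxidation and a sterically controlled mono-methylation.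

Key step: step 7

Assumption: ring positions are labelled as in the analysis; the target has no stereocentre, so no step has to control configuration.

## Route

Step 1
Reactants: 1 thymol
Product: 2 4-bromothymol
Conditions: NBS (1.0 equiv), MeCN, 0 °C → rt
Reagents that add atoms: N-bromosuccinimide, O=C1CCC(=O)N1Br
Why: Electrophilic aromatic bromination; the hydroxyl group directs to its free para position (the future A4), and NBS in MeCN should deliver a single bromine there and not at the more crowded ortho position.

Step 2
Reactants: 2 4-bromothymol
Product: 3 4-methoxythymol
Conditions: NaOMe (5 equiv), CuBr (10 mol %), EtOAc (cat.), MeOH/DMF, 110 °C; aq. HCl work-up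
Reagents that add atoms: sodium methoxide, C[O-].[Na+]
Why: Copper-catalysed Ullmann-type methoxylation of an aryl bromide; the phenol is carried through as its sodium phenoxide and is returned on acidification.

Step 3
Reactants: 3 4-methoxythymol; 4 trichloroethylene
Product: 6 (E)-1-(1,2-dichlorovinyloxy)-2-isopropyl-4-methoxy-5-methylbenzene, via dichloroacetylene 5 (not isolated)
Conditions: K2CO3 (2 equiv), DMF, 70 °C
Reagents that add atoms: none
Why: Base-induced dehydrochlorination of trichloroethylene gives dichloroacetylene, to which the phenoxide adds; anti protonation gives the (E)-1,2-dichlorovinyl ether. This O-dichlorovinylation of phenols is the standard entry to aryl ynol ethers and forms the future B1–O bond by attack on an unhindered sp carbon.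

Step 4
Reactants: 6 (E)-1-(1,2-dichlorovinyloxy)-2-isopropyl-4-methoxy-5-methylbenzene
Product: 9 1-(2-isopropyl-4-methoxy-5-methylphenoxy)prop-1-yne, via chloroethynyl ether 7 (not isolated), via lithium aryloxyacetylide 8 (not isolated)
Conditions: n-BuLi (2.5 equiv), THF, −78 → −40 °C; then MeI (4 equiv), HMPA, −78 °C → rt; chromatography on Et3N-deactivated silica
Reagents that add atoms: iodomethane, CI
Why: Deprotonation and loss of LiCl give the chloroalkynyl ether, chlorine–lithium exchange gives the lithium aryloxyacetylide, and C-alkylation with MeI in the presence of HMPA gives the propynyl ether; this is the established dichlorovinyl ether route to substituted ynol ethers.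

Step 5
Reactants: 10 3-methylbut-1-yne; 11 trichloroacetyl chloride
Product: 13 4,4-dichloro-3-isopropylcyclobut-2-en-1-one, via dichloroketene 12 (not isolated)
Conditions: Zn–Cu couple, Et2O/DME, 0 °C → rt, slow addition of 11
Reagents that add atoms: none
Why: Zinc dechlorinates trichloroacetyl chloride to dichloroketene, which undergoes [2+2] cycloaddition with the terminal alkyne; the ketene carbonyl carbon bonds to the terminal CH, so isopropyl ends on C3. DME ties up ZnCl2 and so suppresses polymerisation.

Step 6
Reactants: 13 4,4-dichloro-3-isopropylcyclobut-2-en-1-one
Product: 14 3-isopropylcyclobut-2-en-1-one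
Conditions: Zn dust, AcOH, TMEDA, EtOH, 0 °C → rt
Reagents that add atoms: none
Why: Reductive dechlorination of the α,α-dichloro ketone through zinc enolates; the amine-buffered conditions are the standard ones that remove both chlorines from 4,4-dichlorocyclobutenones without reducing or opening the strained enone.

Step 7
Reactants: 9 1-(2-isopropyl-4-methoxy-5-methylphenoxy)prop-1-yne; 14 3-isopropylcyclobut-2-en-1-one
Product: 19 5-isopropyl-2-methyl-3-(2-isopropyl-4-methoxy-5-methylphenoxy)phenol, via isopropylvinylketene 15 (not isolated), via 4-alkenylcyclobutenone 16 (not isolated), via dienylketene 17 (not isolated), via cyclohexadienone 18 (not isolated)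
Conditions: 14 (1.5–2 equiv), toluene (0.5 M), sealed tube, 80 → 110 °C; then KOH, MeOH, rt
Reagents that add atoms: none
Why: Heating 14 causes four-electron electrocyclic opening (cleavage of C1–C4) to vinylketene 15, whose ketene C=C adds to ynol ether 9 in a polarity-controlled [2+2] cycloaddition that forms B2–B3 and B1–B6 and gives 16. Cyclobutenone 16 opens in a second four-electron step to the (E)-dienylketene 17, which closes ring B by a thermally allowed disrotatory six-electron electrocyclisation (new bond B3–B4, the former C1–C4 bond of 14) to dienone 18; tautomerisation to phenol 19 makes the cascade irreversible. The closest known reaction is the Danheiser benzannulation of cyclobutenones with alkoxy- and siloxyalkynes, of which this is the aryloxyalkyne case. No stereocentre survives, since the single sp3 centre of racemic 16 is erased on ring opening. The selectivity needed is the orientation of the [2+2] step: the methyl-bearing alkyne carbon of 9 is the nucleophilic terminus (β to oxygen) and bonds to the electrophilic ketene carbonyl carbon (future B3), so the aryloxy carbon joins the ketene α-carbon (future B6) and the B1 oxygen ends meta to the new hydroxyl and next to the unsubstituted B6. Only the isomer of 17 with the alkenyl group cis to the ketene can cyclise, and because outward opening of 16 is reversible the material should be funnelled through the productive isomer. The aryloxy group cannot undergo the retro-ene loss of alkene that limits alkyl ynol ethers at these temperatures, the 4-methoxy group of ring A keeps the ether oxygen a good donor, and the KOH/MeOH treatment returns any 19 that was O-acylated by excess 15.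

Step 8
Reactants: 19 5-isopropyl-2-methyl-3-(2-isopropyl-4-methoxy-5-methylphenoxy)phenol
Product: 20 5-isopropyl-2-methyl-3-(2-isopropyl-4-methoxy-5-methylphenoxy)cyclohexa-2,5-diene-1,4-dione
Conditions: (KSO3)2NO (2.5 equiv), KH2PO4 buffer, acetone/H2O, rt
Reagents that add atoms: dipotassium nitrosodisulfonate, [K+].[K+].[O]N(S(=O)(=O)[O-])S(=O)(=O)[O-]
Why: Teuber oxidation: the first equivalent of the nitroxyl radical gives the phenoxyl radical, the second couples at the free para carbon B6 and loses imidodisulfonate to give the para-quinone. The ortho position B2 is blocked and ring A has no free phenol, so it is untouched.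

Step 9
Reactants: 20 5-isopropyl-2-methyl-3-(2-isopropyl-4-methoxy-5-methylphenoxy)cyclohexa-2,5-diene-1,4-dione
Product: 21 5-isopropyl-2-methyl-3-(2-isopropyl-4-methoxy-5-methylphenoxy)benzene-1,4-diol
Conditions: Na2S2O4 (excess), EtOAc/H2O, rt, N2
Reagents that add atoms: none
Why: Two-electron reduction of a para-quinone to its hydroquinone by dithionite, a mild and general reaction that leaves the aryl ethers alone; the product is kept under inert gas and used at once.

Step 10
Reactants: 21 5-isopropyl-2-methyl-3-(2-isopropyl-4-methoxy-5-methylphenoxy)benzene-1,4-diol
Product: 22 6-isopropyl-4-methoxy-3-methyl-2-(2-isopropyl-4-methoxy-5-methylphenoxy)phenol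
Conditions: MeI (1.05 equiv), K2CO3 (1.1 equiv), degassed acetone, rt, Ar
Reagents that add atoms: iodomethane, CI
Why: Williamson ether synthesis under steric control: the B3 hydroxyl lies between methyl and hydrogen, the B6 hydroxyl between isopropyl and the bulky twisted aryloxy group, so one equivalent of MeI should alkylate B3. Hindered hydroquinones such as tert-butylhydroquinone are known to methylate preferentially at the hydroxyl remote from the bulky group.

## Compound list

1 | thymol (2-isopropyl-5-methylphenol) | CC(C)c1ccc(C)cc1O | starting material
2 | 4-bromothymol (4-bromo-2-isopropyl-5-methylphenol) | CC(C)c1cc(Br)c(C)cc1O | intermediate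
3 | 4-methoxythymol (2-isopropyl-4-methoxy-5-methylphenol) | CC(C)c1cc(OC)c(C)cc1O | intermediate
4 | trichloroethylene | ClC=C(Cl)Cl | starting material
5 | dichloroacetylene (not isolated) | ClC#CCl | intermediate
6 | (E)-1-(1,2-dichlorovinyloxy)-2-isopropyl-4-methoxy-5-methylbenzene | Cl/C=C(/Cl)Oc1cc(C)c(OC)cc1C(C)C | intermediate
7 | 1-(chloroethynyloxy)-2-isopropyl-4-methoxy-5-methylbenzene (not isolated) | ClC#COc1cc(C)c(OC)cc1C(C)C | intermediate
8 | lithium (2-isopropyl-4-methoxy-5-methylphenoxy)acetylide (not isolated) | [Li]C#COc1cc(C)c(OC)cc1C(C)C | intermediate
9 | 1-(2-isopropyl-4-methoxy-5-methylphenoxy)prop-1-yne | CC#COc1cc(C)c(OC)cc1C(C)C | intermediate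
10 | 3-methylbut-1-yne | CC(C)C#C | starting material
11 | trichloroacetyl chloride | O=C(Cl)C(Cl)(Cl)Cl | starting material
12 | dichloroketene (not isolated) | O=C=C(Cl)Cl | intermediate
13 | 4,4-dichloro-3-isopropylcyclobut-2-en-1-one | CC(C)C1=CC(=O)C1(Cl)Cl | intermediate
14 | 3-isopropylcyclobut-2-en-1-one | CC(C)C1=CC(=O)C1 | intermediate
15 | isopropylvinylketene, 4-methyl-3-methylidenepent-1-en-1-one (not isolated) | CC(C)C(=C)C=C=O | intermediate
16 | racemic 2-methyl-4-(3-methylbut-1-en-2-yl)-3-(2-isopropyl-4-methoxy-5-methylphenoxy)cyclobut-2-en-1-one (not isolated) | CC(C)C(=C)C1C(=O)C(C)=C1Oc1cc(C)c(OC)cc1C(C)C | intermediate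
17 | (3E)-2,6-dimethyl-5-methylidene-3-(2-isopropyl-4-methoxy-5-methylphenoxy)hepta-1,3-dien-1-one (not isolated) | O=C=C(C)/C(Oc1cc(C)c(OC)cc1C(C)C)=C\C(=C)C(C)C | intermediate
18 | 5-isopropyl-2-methyl-3-(2-isopropyl-4-methoxy-5-methylphenoxy)cyclohexa-2,4-dien-1-one (not isolated) | CC(C)C1=CC(Oc2cc(C)c(OC)cc2C(C)C)=C(C)C(=O)C1 | intermediate
19 | 5-isopropyl-2-methyl-3-(2-isopropyl-4-methoxy-5-methylphenoxy)phenol | CC(C)c1cc(O)c(C)c(Oc2cc(C)c(OC)cc2C(C)C)c1 | intermediate
20 | 5-isopropyl-2-methyl-3-(2-isopropyl-4-methoxy-5-methylphenoxy)cyclohexa-2,5-diene-1,4-dione | CC(C)C1=CC(=O)C(C)=C(Oc2cc(C)c(OC)cc2C(C)C)C1=O | intermediate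
21 | 5-isopropyl-2-methyl-3-(2-isopropyl-4-methoxy-5-methylphenoxy)benzene-1,4-diol | CC(C)c1cc(O)c(C)c(Oc2cc(C)c(OC)cc2C(C)C)c1O | intermediate
22 | 6-isopropyl-4-methoxy-3-methyl-2-(2-isopropyl-4-methoxy-5-methylphenoxy)phenol (CNP0271085.0) | COc1cc(C(C)C)c(Oc2c(C)c(OC)cc(C(C)C)c2O)cc1C | target

## Step count and least certain steps

Total step count: 10. Longest linear sequence: 8 steps (1 → 2 → 3 → 6 → 9 → 19 → 20 → 21 → 22; steps 1–4 and 7–10). Steps 5 and 6 form the two-step side branch to 14.

**Step 7 (key step).** The most likely failure is slow capture of vinylketene 15. The oxygen lone pair of 9 is shared with ring A, which makes this ynol ether less nucleophilic than the alkyl and silyl ynol ethers normally used, and 15 could be consumed by dimerisation or by acylating the product phenol before the [2+2] step occurs. The fallback uses a more nucleophilic siloxyalkyne for the benzannulation and forms the diaryl ether afterwards, while B6 still carries hydrogen, so that each coupling partner has only one ortho substituent. It sets out from 14 and returns at 19. Kowalski ester homologation of ethyl propanoate with O-silylation by i-Pr3SiCl gives 1-(triisopropylsilyloxy)prop-1-yne F1. Heating F1 with 14 in toluene gives 5-isopropyl-2-methyl-3-(triisopropylsilyloxy)phenol F2, a mono-silyl ether of a symmetric resorcinol whose free hydroxyl can therefore serve as the B1 oxygen. Bromination of commercial carvacrol methyl ether para to its methoxy group (NBS, MeCN) gives 1-bromo-2-isopropyl-4-methoxy-5-methylbenzene F3. Ullmann coupling of F2 with F3 (CuI, picolinic acid, K3PO4, DMSO, 90 °C) gives triisopropyl[5-isopropyl-2-methyl-3-(2-isopropyl-4-methoxy-5-methylphenoxy)phenoxy]silane F4, and desilylation with tetrabutylammonium fluoride in THF gives 19.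

**Step 8.** Two processes could go wrong: attack at the ortho position B4, leading to an ortho-quinone, or slow coupling of the bulky nitrosodisulfonate radical at the para carbon B6 (which is flanked by isopropyl and aryloxy), leaving the phenoxyl radical to dimerise. The fallback brings in the B6 heteroatom by electrophilic substitution with a small electrophile. It sets out from 19 and returns at 20. Para-nitrosation (NaNO2, AcOH/EtOH, 0 °C) gives 5-isopropyl-2-methyl-4-nitroso-3-(2-isopropyl-4-methoxy-5-methylphenoxy)phenol F5 (in equilibrium with its quinone oxime tautomer). Reduction with Na2S2O4 gives 4-amino-5-isopropyl-2-methyl-3-(2-isopropyl-4-methoxy-5-methylphenoxy)phenol F6. Oxidation with FeCl3 in aqueous HCl, with hydrolytic loss of the nitrogen as NH4Cl, gives quinone 20.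

**Step 10.** The risk is loss of site selectivity, that is methylation at B6–OH (the more acidic hydroxyl, next to the aryloxy oxygen) or at both hydroxyls, together with re-oxidation of the hydroquinone anion to 20 by traces of air. The fallback differentiates the two oxygens at the moment the B6 oxygen is introduced. It sets out from 19, bypasses 20 and 21, and returns at 22. Elbs persulfate oxidation (K2S2O8, aqueous KOH, pyridine, 0 °C → rt) attaches a sulfate ester para to the phenol and gives potassium 4-hydroxy-6-isopropyl-3-methyl-2-(2-isopropyl-4-methoxy-5-methylphenoxy)phenyl sulfate F7. Methylation of its only free hydroxyl (MeI, K2CO3, DMF) gives potassium 6-isopropyl-4-methoxy-3-methyl-2-(2-isopropyl-4-methoxy-5-methylphenoxy)phenyl sulfate F8. Hydrolysis of the aryl sulfate in warm aqueous HCl gives 22.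

**Step 4.** Likely problems are incomplete C-methylation of acetylide 8 (protonation on work-up to the terminal aryloxyacetylene), expulsion of aryloxide from the lithiated vinyl chloride, and hydration of 9 on acidic silica. The fallback builds the alkyne by copper-catalysed vinylation and elimination instead of organolithium chemistry. It sets out from 3 and returns at 9. Coupling of 3 with 1,1-dibromoprop-1-ene (CuI, 2,2'-bipyridine, K3PO4, toluene, 110 °C) gives (Z)-1-(1-bromoprop-1-enyloxy)-2-isopropyl-4-methoxy-5-methylbenzene F9, and dehydrobromination with t-BuOK in THF gives 9.

**Step 2.** The bromide reacts as an electron-rich phenoxide, so substitution may be slow and reductive loss of bromine (back to 1) may compete. The fallback introduces the methoxy group by oxidative dearomatisation. It sets out from 1 and returns at 3. Oxidation of 1 with PhI(OAc)2 (2 equiv) in MeOH gives 2-isopropyl-4,4-dimethoxy-5-methylcyclohexa-2,5-dien-1-one F10 (a quinone monoketal), and reductive aromatisation with Zn dust in AcOH expels one methoxy group and gives 3.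

## Further compounds

F1 | step 7 | 1-(triisopropylsilyloxy)prop-1-yne | CC#CO[Si](C(C)C)(C(C)C)C(C)C
F2 | step 7 | 5-isopropyl-2-methyl-3-(triisopropylsilyloxy)phenol | CC(C)c1cc(O)c(C)c(O[Si](C(C)C)(C(C)C)C(C)C)c1
F3 | step 7 | 1-bromo-2-isopropyl-4-methoxy-5-methylbenzene | COc1cc(C(C)C)c(Br)cc1C
F4 | step 7 | triisopropyl[5-isopropyl-2-methyl-3-(2-isopropyl-4-methoxy-5-methylphenoxy)phenoxy]silane | CC(C)c1cc(O[Si](C(C)C)(C(C)C)C(C)C)c(C)c(Oc2cc(C)c(OC)cc2C(C)C)c1
F5 | step 8 | 5-isopropyl-2-methyl-4-nitroso-3-(2-isopropyl-4-methoxy-5-methylphenoxy)phenol | CC(C)c1cc(O)c(C)c(Oc2cc(C)c(OC)cc2C(C)C)c1N=O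
F6 | step 8 | 4-amino-5-isopropyl-2-methyl-3-(2-isopropyl-4-methoxy-5-methylphenoxy)phenol | CC(C)c1cc(O)c(C)c(Oc2cc(C)c(OC)cc2C(C)C)c1N
F7 | step 10 | potassium 4-hydroxy-6-isopropyl-3-methyl-2-(2-isopropyl-4-methoxy-5-methylphenoxy)phenyl sulfate | [K+].CC(C)c1cc(O)c(C)c(Oc2cc(C)c(OC)cc2C(C)C)c1OS(=O)(=O)[O-]
F8 | step 10 | potassium 6-isopropyl-4-methoxy-3-methyl-2-(2-isopropyl-4-methoxy-5-methylphenoxy)phenyl sulfate | [K+].COc1cc(C(C)C)c(OS(=O)(=O)[O-])c(Oc2cc(C)c(OC)cc2C(C)C)c1C
F9 | step 4 | (Z)-1-(1-bromoprop-1-enyloxy)-2-isopropyl-4-methoxy-5-methylbenzene | C/C=C(\Br)Oc1cc(C)c(OC)cc1C(C)C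
F10 | step 2 | 2-isopropyl-4,4-dimethoxy-5-methylcyclohexa-2,5-dien-1-one | CC(C)C1=CC(OC)(OC)C(C)=CC1=O
A1 | alternative 1 | 2-hydroxy-6-isopropyl-4-methoxy-3-methylphenyl 2-fluoro-5-methoxy-4-methylbenzoate | O=C(Oc1c(C(C)C)cc(OC)c(C)c1O)c1cc(OC)c(C)cc1F
A2 | alternative 1 | 9-isopropyl-2,7-dimethoxy-3,6-dimethyl-11H-dibenzo[b,e][1,4]dioxepin-11-one | O=C1Oc2c(C(C)C)cc(OC)c(C)c2Oc2cc(C)c(OC)cc12
A3 | alternative 2 | 5-hydroxy-2-isopropyl-6-methoxy-5-methyl-4-(2-isopropyl-4-methoxy-5-methylphenoxy)octa-1,7-dien-3-one (mixture of diastereomers) | C=C(C(C)C)C(=O)C(Oc1cc(C)c(OC)cc1C(C)C)C(C)(O)C(OC)C=C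
A4 | alternative 2 | 5-hydroxy-2-isopropyl-4-methoxy-5-methyl-6-(2-isopropyl-4-methoxy-5-methylphenoxy)cyclohex-2-en-1-one (mixture of diastereomers) | O=C1C(C(C)C)=CC(OC)C(C)(O)C1Oc1cc(C)c(OC)cc1C(C)C
A5 | alternative 3 | racemic 4-(tert-butyldimethylsilyloxy)-2-methyl-4-(3-methylbut-1-en-2-yl)-3-(2-isopropyl-4-methoxy-5-methylphenoxy)cyclobut-2-en-1-one | O=C1C(C)=C(Oc2cc(C)c(OC)cc2C(C)C)C1(O[Si](C)(C)C(C)(C)C)C(=C)C(C)C
A6 | alternative 3 | 4-(tert-butyldimethylsilyloxy)-5-isopropyl-2-methyl-3-(2-isopropyl-4-methoxy-5-methylphenoxy)phenol | CC(C)c1cc(O)c(C)c(Oc2cc(C)c(OC)cc2C(C)C)c1O[Si](C)(C)C(C)(C)C
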